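**Retrosynthetic overview**

1. Kanzonol I (29) ⇐ MOM ether 28 ⇐ phenol alcohol 27 (Mitsunobu closure of O1–C2; ring C is formed last) ⇐ imide 26 (Evans alkylation makes C3–C4 and sets C3) ⇐ chromenylacetyl oxazolidinone 24 + ring A benzylic bromide 10.
2. Chromene fragment 20 ⇐ redox-active ester 18 + acetylene 19: a photoredox decarboxylative radical (4+2) annulation builds the pyran ring on ring B by forming the CMe2–CH bond and the CH–aryl bond in one operation; 18 ⇐ 2,4-dihydroxyphenylacetic acid 11 via lactone 12, which tells the two phenols apart.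
3. Enabling feature: C2 of the pyran ring is a quaternary carbon carrying the ring oxygen and two methyl groups, so it can be released as a tertiary α-aryloxy radical from a carboxylic acid (CO2 as traceless activating group); on ring B the only free position ortho to that oxygen is C3', flanked by the oxygenated C2' and C4', because C1' carries the side chain; the cis CH=CH unit (C3=C4 of the chromene) maps onto acetylene.
4. Ring A fragment 10 ⇐ salicylaldehyde 7 ⇐ phenol 6 ⇐ 1,3-dimethoxybenzene 1 (lithiation/prenylation, sterically directed C–H borylation/oxidation, ortho-formylation).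
5. Order of ring formation: rings A and B are bought as benzene rings; pyran ring of the chromene (step 12); ring C of the chroman (step 17).

Key step: step 12

Remark on the chemistry: the stereocentre C3 in the SMILES is (R); with the priorities of this skeleton, (R)-4-benzyloxazolidin-2-one is the auxiliary that should give this configuration in the enolate alkylation.

**Route**

Step 1
Reactants: 1 1,3-dimethoxybenzene; 2 1-bromo-3-methylbut-2-ene (prenyl bromide)
Product: 4 1,3-dimethoxy-2-(3-methylbut-2-en-1-yl)benzene, via 2,6-dimethoxyphenyllithium 3 (not isolated)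
Conditions: n-BuLi, THF, 0 °C to rt; then 2, 0 °C to rt
Reagents that add atoms: n-butyllithium, [Li]CCCC (lithium of 3 only)
Why: Directed ortho-lithiation of 1,3-dimethoxybenzene occurs at C2 between the two methoxy groups, and the aryllithium is alkylated by the primary allylic bromide at its unhindered terminus (SN2), which places the prenyl group between the two methoxy groups.

Step 2
Reactants: 4 1,3-dimethoxy-2-(3-methylbut-2-en-1-yl)benzene
Product: 6 3,5-dimethoxy-4-(3-methylbut-2-en-1-yl)phenol, via aryl pinacol boronate 5 (not isolated)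
Conditions: [Ir(OMe)(cod)]2 (1.5 mol%), 4,4'-di-tert-butyl-2,2'-bipyridine (3 mol%), B2pin2, THF, 80 °C; then NaOH, 30% H2O2, THF/H2O, 0 °C
Reagents that add atoms: bis(pinacolato)diboron, CC1(C)OB(OC1(C)C)B1OC(C)(C)C(C)(C)O1 (boryl group of 5 only); hydrogen peroxide, OO (phenol oxygen of 6)
Why: Iridium-catalysed C–H borylation is governed by sterics and should take the only ring C–H that is not ortho to a substituent (C5, para to the prenyl group), the trisubstituted alkene being a poor substrate for the iridium boryl catalyst, and alkaline peroxide then converts the aryl boronate into the phenol without epoxidising the alkene (one-pot C–H borylation/oxidation).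

Step 3
Reactants: 6 3,5-dimethoxy-4-(3-methylbut-2-en-1-yl)phenol
Product: 7 6-hydroxy-2,4-dimethoxy-3-(3-methylbut-2-en-1-yl)benzaldehyde
Conditions: MgCl2, Et3N, paraformaldehyde, MeCN, reflux; dilute HCl work-up
Reagents that add atoms: paraformaldehyde (formaldehyde), C=O
Why: Magnesium phenoxide-mediated ortho-formylation with paraformaldehyde (Casnati–Skattebøl type) delivers the formyl group only ortho to the phenol, and the two ortho positions of 6 are equivalent by symmetry.

Step 4
Reactants: 7 6-hydroxy-2,4-dimethoxy-3-(3-methylbut-2-en-1-yl)benzaldehyde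
Product: 8 2-(hydroxymethyl)-3,5-dimethoxy-4-(3-methylbut-2-en-1-yl)phenol
Conditions: NaBH4, MeOH/THF, 0 °C; neutral work-up
Reagents that add atoms: none
Why: Chemoselective borohydride reduction of the aldehyde leaves the alkene untouched and gives the salicyl alcohol, which is kept neutral to basic because it is prone to acid-induced loss of water.

Step 5
Reactants: 8 2-(hydroxymethyl)-3,5-dimethoxy-4-(3-methylbut-2-en-1-yl)phenol
Product: 9 2-(hydroxymethyl)-3,5-dimethoxy-4-(3-methylbut-2-en-1-yl)phenyl 2,2-dimethylpropanoate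
Conditions: PivCl (1.05 equiv), Et3N, CH2Cl2, −20 to 0 °C
Reagents that add atoms: pivaloyl chloride, CC(C)(C)C(Cl)=O
Why: With an acid chloride and Et3N in the absence of an acyl-transfer catalyst the phenol should be acylated much faster than the neutral, doubly ortho-flanked benzylic alcohol (chemoselective O-acylation), and the electron-withdrawing pivalate both protects the phenol and tempers the benzylic position for the next two steps.

Step 6
Reactants: 9 2-(hydroxymethyl)-3,5-dimethoxy-4-(3-methylbut-2-en-1-yl)phenyl 2,2-dimethylpropanoate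
Product: 10 2-(bromomethyl)-3,5-dimethoxy-4-(3-methylbut-2-en-1-yl)phenyl 2,2-dimethylpropanoate
Conditions: CBr4, PPh3, CH2Cl2, 0 °C; used at once
Reagents that add atoms: carbon tetrabromide, BrC(Br)(Br)Br
Why: Appel bromination converts the primary benzylic alcohol into the bromide under neutral conditions that spare the prenyl group and the aryl ester.

Step 7
Reactants: 11 2-(2,4-dihydroxyphenyl)acetic acid
Product: 12 6-hydroxybenzofuran-2(3H)-one
Conditions: TsOH·H2O (cat.), toluene, reflux, Dean–Stark
Reagents that add atoms: none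
Why: Acid-catalysed lactonisation (intramolecular Fischer esterification) can engage only the phenol ortho to the acetic acid chain in a five-membered ring, which differentiates the two phenols of 11.

Step 8
Reactants: 12 6-hydroxybenzofuran-2(3H)-one
Product: 13 6-(methoxymethoxy)benzofuran-2(3H)-one
Conditions: MOMCl, i-Pr2NEt, CH2Cl2, 0 °C to rt
Reagents that add atoms: chloromethyl methyl ether, COCCl
Why: Alkylation of the only free phenol with chloromethyl methyl ether under a hindered amine base gives the MOM ether while the lactone stays closed.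

Step 9
Reactants: 13 6-(methoxymethoxy)benzofuran-2(3H)-one; 14 benzyl 2-bromo-2-methylpropanoate
Product: 16 benzyl 2-[2-(2-methoxy-2-oxoethyl)-5-(methoxymethoxy)phenoxy]-2-methylpropanoate, via methyl 2-[2-hydroxy-4-(methoxymethoxy)phenyl]acetate 15 (not isolated)
Conditions: Cs2CO3, MeOH, rt; evaporate; then 14, DMF, 60 °C
Reagents that add atoms: methanol, CO
Why: Methoxide opens the aryl lactone (transesterification) to unmask the ortho phenoxide, which is then O-alkylated by the tertiary α-bromo ester in a Williamson-type substitution of the kind used for aryloxyisobutyrates.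

Step 10
Reactants: 16 benzyl 2-[2-(2-methoxy-2-oxoethyl)-5-(methoxymethoxy)phenoxy]-2-methylpropanoate
Product: 17 2-[2-(2-methoxy-2-oxoethyl)-5-(methoxymethoxy)phenoxy]-2-methylpropanoic acid
Conditions: H2 (1 atm), Pd/C (10% palladium on carbon), EtOAc, rt
Reagents that add atoms: none
Why: Hydrogenolysis cleaves the benzyl ester selectively, since the methyl ester, the MOM acetal and the aryl ethers are inert and no alkene is present at this stage.

Step 11
Reactants: 17 2-[2-(2-methoxy-2-oxoethyl)-5-(methoxymethoxy)phenoxy]-2-methylpropanoic acid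
Product: 18 1,3-dioxoisoindolin-2-yl 2-[2-(2-methoxy-2-oxoethyl)-5-(methoxymethoxy)phenoxy]-2-methylpropanoate
Conditions: N-hydroxyphthalimide, N,N'-diisopropylcarbodiimide, DMAP (cat.), CH2Cl2, rt
Reagents that add atoms: N-hydroxyphthalimide, ON1C(=O)c2ccccc2C1=O
Why: Carbodiimide coupling (Steglich-type esterification) with N-hydroxyphthalimide converts the hindered acid into the redox-active N-(acyloxy)phthalimide.

Step 12
Reactants: 18 1,3-dioxoisoindolin-2-yl 2-[2-(2-methoxy-2-oxoethyl)-5-(methoxymethoxy)phenoxy]-2-methylpropanoate; 19 acetylene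
Product: 20 methyl 2-[5-(methoxymethoxy)-2,2-dimethyl-2H-chromen-8-yl]acetate
Conditions: fac-Ir(ppy)3 (1 mol%), acetylene (balloon, about 1 atm), degassed MeCN, 450 nm LEDs, rt
Reagents that add atoms: none
Why: Proposed new method: the photoexcited iridium complex reduces the N-(acyloxy)phthalimide by single-electron transfer, and loss of CO2 and phthalimide anion gives the tertiary α-aryloxy radical at the carbon bearing the two methyl groups; this nucleophilic radical adds to acetylene (first new C–C bond), the resulting σ-vinyl radical attacks ring B at C3' (second new C–C bond), and the cyclohexadienyl radical is oxidised by the tetravalent iridium species and deprotonated by phthalimide anion, so the process is redox-neutral. The closest known reaction types are the photoredox (4+2) radical annulation of N-(acyloxy)phthalimides of aryloxyacetic acids with electron-poor olefins to chromans and the photoredox addition of α-heteroatom-substituted alkyl radicals to acetylene gas; new is their combination with a tertiary radical and acetylene as the two-carbon partner. The pyran ring is closed by a six-membered homolytic aromatic substitution (ortho attack, 6-endo with respect to the arene), and the ring enforces the cis geometry of the new CH=CH unit. No stereocentre is formed. The step needs regioselectivity for C3' over ipso or C1' attack, which the CH2CO2Me group blocking C1' and the two oxygen substituents flanking C3' should secure. It also needs the tertiary radical to add to acetylene before it is oxidised or reduced, which the high acetylene concentration in a solvent that is a poor hydrogen-atom donor should secure.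

Step 13
Reactants: 20 methyl 2-[5-(methoxymethoxy)-2,2-dimethyl-2H-chromen-8-yl]acetate
Product: 21 2-[5-(methoxymethoxy)-2,2-dimethyl-2H-chromen-8-yl]acetic acid
Conditions: LiOH·H2O, THF/MeOH/H2O, rt; then 1 M HCl to pH 4, 0 °C
Reagents that add atoms: lithium hydroxide, [Li+].[OH-]
Why: Saponification of the unhindered methyl ester leaves the MOM ether and the chromene untouched, and cold acidification to pH 4 avoids acetal cleavage.

Step 14
Reactants: 21 2-[5-(methoxymethoxy)-2,2-dimethyl-2H-chromen-8-yl]acetic acid; 22 (4R)-4-benzyloxazolidin-2-one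
Product: 24 (4R)-4-benzyl-3-{2-[5-(methoxymethoxy)-2,2-dimethyl-2H-chromen-8-yl]acetyl}oxazolidin-2-one, via mixed pivalic anhydride 23 (not isolated)
Conditions: PivCl, Et3N, THF, −20 °C; then 22, LiCl, rt
Reagents that add atoms: pivaloyl chloride, CC(C)(C)C(Cl)=O (pivaloyl group of 23 only)
Why: N-Acylation of the oxazolidinone through the mixed pivalic anhydride under Et3N/LiCl activation attaches the chiral auxiliary at the less hindered acyl carbon without strong base.

Step 15
Reactants: 24 (4R)-4-benzyl-3-{2-[5-(methoxymethoxy)-2,2-dimethyl-2H-chromen-8-yl]acetyl}oxazolidin-2-one; 10 2-(bromomethyl)-3,5-dimethoxy-4-(3-methylbut-2-en-1-yl)phenyl 2,2-dimethylpropanoate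
Product: 26 2-{(2R)-3-[(4R)-4-benzyl-2-oxooxazolidin-3-yl]-2-[5-(methoxymethoxy)-2,2-dimethyl-2H-chromen-8-yl]-3-oxopropyl}-3,5-dimethoxy-4-(3-methylbut-2-en-1-yl)phenyl 2,2-dimethylpropanoate, via sodium Z-enolate 25 (not isolated)
Conditions: NaHMDS (1.05 equiv), THF, −78 °C; then 10, −78 to −30 °C; quench cold with AcOH
Reagents that add atoms: sodium bis(trimethylsilyl)amide, C[Si](C)(C)[N-][Si](C)(C)C.[Na+] (sodium of 25 only)
Why: Evans alkylation, in which the chelated sodium Z-enolate is shielded on the face syn to the benzyl group of the (R)-auxiliary, so that the benzylic bromide should add to the opposite face and set the new stereocentre (the later C3) as (R).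

Step 16
Reactants: 26 (the alkylated imide of step 15)
Product: 27 2-{(2R)-3-hydroxy-2-[5-(methoxymethoxy)-2,2-dimethyl-2H-chromen-8-yl]propyl}-3,5-dimethoxy-4-(3-methylbut-2-en-1-yl)phenol
Conditions: LiBH4 (excess), MeOH, THF, 0 °C to rt
Reagents that add atoms: none
Why: Lithium borohydride reductively cleaves the exocyclic imide carbonyl to the primary alcohol without touching the stereocentre (reductive auxiliary removal) and, in excess with methanol, should also reduce the activated aryl pivalate, so that the phenol and the alcohol needed for ring closure are released together.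

Step 17
Reactants: 27 (the phenol alcohol of step 16)
Product: 28 (3R)-5,7-dimethoxy-3-[5-(methoxymethoxy)-2,2-dimethyl-2H-chromen-8-yl]-6-(3-methylbut-2-en-1-yl)chromane
Conditions: PPh3, DIAD, THF, 0 °C to rt
Reagents that add atoms: none
Why: Intramolecular Mitsunobu etherification activates the primary alcohol, which the phenol displaces in a 6-exo-tet closure of the chroman ring, and the stereocentre is not a reacting centre and keeps its (R) configuration.

Step 18
Reactants: 28 (Kanzonol I methoxymethyl ether)
Product: 29 Kanzonol I, 8-[(3R)-5,7-dimethoxy-6-(3-methylbut-2-en-1-yl)chroman-3-yl]-2,2-dimethyl-2H-chromen-5-ol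
Conditions: 2 M aq. HCl, MeOH/THF, 45 °C
Reagents that add atoms: none
Why: Acid-catalysed hydrolysis of the MOM acetal frees the phenol under conditions that a prenyl group flanked by two methoxy groups and a 2,2-dimethylchromene should tolerate.

**Compound list**

1 | 1,3-dimethoxybenzene | COc1cccc(OC)c1 | starting material
2 | 1-bromo-3-methylbut-2-ene (prenyl bromide) | CC(C)=CCBr | starting material
3 | 2,6-dimethoxyphenyllithium | [Li]c1c(OC)cccc1OC | intermediate
4 | 1,3-dimethoxy-2-(3-methylbut-2-en-1-yl)benzene | COc1cccc(OC)c1CC=C(C)C | intermediate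
5 | 2-[3,5-dimethoxy-4-(3-methylbut-2-en-1-yl)phenyl]-4,4,5,5-tetramethyl-1,3,2-dioxaborolane | COc1cc(B2OC(C)(C)C(C)(C)O2)cc(OC)c1CC=C(C)C | intermediate
6 | 3,5-dimethoxy-4-(3-methylbut-2-en-1-yl)phenol | COc1cc(O)cc(OC)c1CC=C(C)C | intermediate
7 | 6-hydroxy-2,4-dimethoxy-3-(3-methylbut-2-en-1-yl)benzaldehyde | COc1cc(O)c(C=O)c(OC)c1CC=C(C)C | intermediate
8 | 2-(hydroxymethyl)-3,5-dimethoxy-4-(3-methylbut-2-en-1-yl)phenol | COc1cc(O)c(CO)c(OC)c1CC=C(C)C | intermediate
9 | 2-(hydroxymethyl)-3,5-dimethoxy-4-(3-methylbut-2-en-1-yl)phenyl 2,2-dimethylpropanoate | COc1cc(OC(=O)C(C)(C)C)c(CO)c(OC)c1CC=C(C)C | intermediate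
10 | 2-(bromomethyl)-3,5-dimethoxy-4-(3-methylbut-2-en-1-yl)phenyl 2,2-dimethylpropanoate | COc1cc(OC(=O)C(C)(C)C)c(CBr)c(OC)c1CC=C(C)C | intermediate
11 | 2-(2,4-dihydroxyphenyl)acetic acid | OC(=O)Cc1ccc(O)cc1O | starting material
12 | 6-hydroxybenzofuran-2(3H)-one | O=C1Cc2ccc(O)cc2O1 | intermediate
13 | 6-(methoxymethoxy)benzofuran-2(3H)-one | COCOc1ccc2CC(=O)Oc2c1 | intermediate
14 | benzyl 2-bromo-2-methylpropanoate | CC(C)(Br)C(=O)OCc1ccccc1 | starting material
15 | methyl 2-[2-hydroxy-4-(methoxymethoxy)phenyl]acetate | COCOc1ccc(CC(=O)OC)c(O)c1 | intermediate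
16 | benzyl 2-[2-(2-methoxy-2-oxoethyl)-5-(methoxymethoxy)phenoxy]-2-methylpropanoate | COCOc1ccc(CC(=O)OC)c(OC(C)(C)C(=O)OCc2ccccc2)c1 | intermediate
17 | 2-[2-(2-methoxy-2-oxoethyl)-5-(methoxymethoxy)phenoxy]-2-methylpropanoic acid | COCOc1ccc(CC(=O)OC)c(OC(C)(C)C(=O)O)c1 | intermediate
18 | 1,3-dioxoisoindolin-2-yl 2-[2-(2-methoxy-2-oxoethyl)-5-(methoxymethoxy)phenoxy]-2-methylpropanoate | COCOc1ccc(CC(=O)OC)c(OC(C)(C)C(=O)ON2C(=O)c3ccccc3C2=O)c1 | intermediate
19 | acetylene (ethyne) | C#C | starting material
20 | methyl 2-[5-(methoxymethoxy)-2,2-dimethyl-2H-chromen-8-yl]acetate | COCOc1ccc(CC(=O)OC)c2OC(C)(C)C=Cc12 | intermediate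
21 | 2-[5-(methoxymethoxy)-2,2-dimethyl-2H-chromen-8-yl]acetic acid | COCOc1ccc(CC(=O)O)c2OC(C)(C)C=Cc12 | intermediate
22 | (4R)-4-benzyloxazolidin-2-one | O=C1OC[C@@H](Cc2ccccc2)N1 | starting material
23 | 2-[5-(methoxymethoxy)-2,2-dimethyl-2H-chromen-8-yl]acetic 2,2-dimethylpropanoic anhydride | COCOc1ccc(CC(=O)OC(=O)C(C)(C)C)c2OC(C)(C)C=Cc12 | intermediate
24 | (4R)-4-benzyl-3-{2-[5-(methoxymethoxy)-2,2-dimethyl-2H-chromen-8-yl]acetyl}oxazolidin-2-one | COCOc1ccc(CC(=O)N3[C@H](Cc4ccccc4)COC3=O)c2OC(C)(C)C=Cc12 | intermediate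
25 | sodium (Z)-enolate of imide 24 | COCOc1ccc(/C=C(\[O-])N3[C@H](Cc4ccccc4)COC3=O)c2OC(C)(C)C=Cc12.[Na+] | intermediate
26 | 2-{(2R)-3-[(4R)-4-benzyl-2-oxooxazolidin-3-yl]-2-[5-(methoxymethoxy)-2,2-dimethyl-2H-chromen-8-yl]-3-oxopropyl}-3,5-dimethoxy-4-(3-methylbut-2-en-1-yl)phenyl 2,2-dimethylpropanoate | COCOc1ccc([C@@H](Cc5c(OC)c(CC=C(C)C)c(OC)cc5OC(=O)C(C)(C)C)C(=O)N3[C@H](Cc4ccccc4)COC3=O)c2OC(C)(C)C=Cc12 | intermediate
27 | 2-{(2R)-3-hydroxy-2-[5-(methoxymethoxy)-2,2-dimethyl-2H-chromen-8-yl]propyl}-3,5-dimethoxy-4-(3-methylbut-2-en-1-yl)phenol | COCOc1ccc([C@@H](Cc3c(OC)c(CC=C(C)C)c(OC)cc3O)CO)c2OC(C)(C)C=Cc12 | intermediate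
28 | (3R)-5,7-dimethoxy-3-[5-(methoxymethoxy)-2,2-dimethyl-2H-chromen-8-yl]-6-(3-methylbut-2-en-1-yl)chromane | COCOc1ccc([C@@H]3COc4cc(OC)c(CC=C(C)C)c(OC)c4C3)c2OC(C)(C)C=Cc12 | intermediate
29 | Kanzonol I, 8-[(3R)-5,7-dimethoxy-6-(3-methylbut-2-en-1-yl)chroman-3-yl]-2,2-dimethyl-2H-chromen-5-ol | COc1cc2c(c(OC)c1CC=C(C)C)C[C@H](c1ccc(O)c3c1OC(C)(C)C=C3)CO2 | target

**Step count and risks**

Total step count: 18. Longest linear sequence: 12 steps (steps 7 to 18, from 11 to 29).

Steps most likely to fail:

Step 12 (proposed new method). The tertiary α-aryloxy radical may be oxidised, reduced or quenched by 1,5-hydrogen transfer from the neighbouring benzylic CH2 before it adds to acetylene, and the vinyl radical may abstract hydrogen before it closes onto ring B. The fallback uses known chemistry, sets out from 13 and returns at 20. Lactone 13 is opened with K2CO3 in MeOH and phenol 15 is isolated. Compound 15 is O-alkylated with 3-chloro-3-methylbut-1-yne (CuCl2·2H2O cat., DBU, MeCN, 0 °C) to give the aryl propargyl ether methyl 2-[4-(methoxymethoxy)-2-[(2-methylbut-3-yn-2-yl)oxy]phenyl]acetate F1. Heating F1 in N,N-diethylaniline (about 190 °C) should trigger the aromatic propargyl Claisen rearrangement, 1,5-hydrogen shift and oxa-6π electrocyclisation at the only free ortho position, which gives 20.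

Step 15. The electron-rich benzylic bromide 10 may ionise and self-condense, and substitution at the doubly ortho-substituted benzylic carbon may be slow enough for the enolate to decompose or the product to epimerise. The fallback avoids the benzylic halide, sets out from 21 and 7 and returns at 27. Acid 21 is loaded, by the protocol of step 14 through anhydride 23, with (S)-4-benzyloxazolidin-2-one to give the imide (4S)-4-benzyl-3-{2-[5-(methoxymethoxy)-2,2-dimethyl-2H-chromen-8-yl]acetyl}oxazolidin-2-one F2. Aldehyde 7 is acylated (PivCl, Et3N, DMAP) to the aldehyde 2-formyl-3,5-dimethoxy-4-(3-methylbut-2-en-1-yl)phenyl 2,2-dimethylpropanoate F3. An Evans syn aldol reaction of F2 with F3 (Bu2BOTf, i-Pr2NEt, CH2Cl2, −78 to 0 °C, buffered H2O2 work-up) should give the aldol adduct (4S)-4-benzyl-3-{(2S,3S)-3-[2,4-dimethoxy-3-(3-methylbut-2-en-1-yl)-6-(pivaloyloxy)phenyl]-3-hydroxy-2-[5-(methoxymethoxy)-2,2-dimethyl-2H-chromen-8-yl]propanoyl}oxazolidin-2-one F4. The boron aldol uses the enolate face opposite to that used in the sodium enolate alkylation, hence the enantiomeric auxiliary. The benzylic hydroxyl is removed by Barton–McCombie deoxygenation: 1,1'-thiocarbonyldiimidazole and DMAP give the thiocarbonylimidazolide of the aldol adduct F5, and Bu3SnH with AIBN in toluene at 80 °C gives the imide (4S)-4-benzyl-3-{(2R)-3-[2,4-dimethoxy-3-(3-methylbut-2-en-1-yl)-6-(pivaloyloxy)phenyl]-2-[5-(methoxymethoxy)-2,2-dimethyl-2H-chromen-8-yl]propanoyl}oxazolidin-2-one F6. Treatment of F6 with LiBH4 and MeOH as in step 16 should give 27.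

Step 2. The iridium hydride and boryl species may hydroborate or isomerise the prenyl double bond, or borylation may be incomplete. The fallback sets out from 2 (with commercial 3,5-dimethoxyphenol) and returns at 6. The phenol is silylated (TIPSCl, imidazole, DMF) to the silyl ether (3,5-dimethoxyphenoxy)tri(propan-2-yl)silane F7. Directed lithiation between the two methoxy groups (n-BuLi, THF, 0 °C) and alkylation with 2 should give the silyl ether [3,5-dimethoxy-4-(3-methylbut-2-en-1-yl)phenoxy]tri(propan-2-yl)silane F8. Bu4NF in THF then frees 6.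

Further compounds
F1 | step 12 | methyl 2-[4-(methoxymethoxy)-2-[(2-methylbut-3-yn-2-yl)oxy]phenyl]acetate | COCOc1ccc(CC(=O)OC)c(OC(C)(C)C#C)c1
F2 | step 15 | (4S)-4-benzyl-3-{2-[5-(methoxymethoxy)-2,2-dimethyl-2H-chromen-8-yl]acetyl}oxazolidin-2-one | COCOc1ccc(CC(=O)N3[C@@H](Cc4ccccc4)COC3=O)c2OC(C)(C)C=Cc12
F3 | step 15 | 2-formyl-3,5-dimethoxy-4-(3-methylbut-2-en-1-yl)phenyl 2,2-dimethylpropanoate | COc1cc(OC(=O)C(C)(C)C)c(C=O)c(OC)c1CC=C(C)C
F4 | step 15 | (4S)-4-benzyl-3-{(2S,3S)-3-[2,4-dimethoxy-3-(3-methylbut-2-en-1-yl)-6-(pivaloyloxy)phenyl]-3-hydroxy-2-[5-(methoxymethoxy)-2,2-dimethyl-2H-chromen-8-yl]propanoyl}oxazolidin-2-one | COCOc1ccc([C@@H]([C@H](O)c5c(OC)c(CC=C(C)C)c(OC)cc5OC(=O)C(C)(C)C)C(=O)N3[C@@H](Cc4ccccc4)COC3=O)c2OC(C)(C)C=Cc12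
F5 | step 15 | O-(imidazol-1-ylthiocarbonyl) derivative of F4 (thiocarbonylimidazolide) | COCOc1ccc([C@@H]([C@H](OC(=S)n6ccnc6)c5c(OC)c(CC=C(C)C)c(OC)cc5OC(=O)C(C)(C)C)C(=O)N3[C@@H](Cc4ccccc4)COC3=O)c2OC(C)(C)C=Cc12
F6 | step 15 | (4S)-4-benzyl-3-{(2R)-3-[2,4-dimethoxy-3-(3-methylbut-2-en-1-yl)-6-(pivaloyloxy)phenyl]-2-[5-(methoxymethoxy)-2,2-dimethyl-2H-chromen-8-yl]propanoyl}oxazolidin-2-one | COCOc1ccc([C@@H](Cc5c(OC)c(CC=C(C)C)c(OC)cc5OC(=O)C(C)(C)C)C(=O)N3[C@@H](Cc4ccccc4)COC3=O)c2OC(C)(C)C=Cc12
F7 | step 2 | (3,5-dimethoxyphenoxy)tri(propan-2-yl)silane | COc1cc(OC)cc(O[Si](C(C)C)(C(C)C)C(C)C)c1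
F8 | step 2 | [3,5-dimethoxy-4-(3-methylbut-2-en-1-yl)phenoxy]tri(propan-2-yl)silane | COc1cc(O[Si](C(C)C)(C(C)C)C(C)C)cc(OC)c1CC=C(C)C
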